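**Plan**

1. Retrosynthesis: both O-benzyl groups are put back. The tetralin is then cut at C1–C8a and, in the same operation, at the bond from C1 to the ipso carbon C1' of the guaiacyl ring. This leaves an aryl Grignard reagent and a 2-hydroxytetrahydrofuran whose hemiacetal carbon is C1. The lactol goes back (C1–C2 cut) to a β-benzyl-γ-butyrolactone, and this (C3–C4 Stobbe cut) to an aldehyde and dimethyl succinate.
2. Forward: arene aldehyde → Stobbe half-ester → asymmetric hydrogenation → γ-lactone → C1 added as a dimethyl acetal → LiAlH4/H3O+ moves the oxygen ring from the C2 carboxyl carbon onto C1 → the Grignard reagent joins the guaiacyl ring to C1 and acid closes the carbocycle (C1–C8a), opening the temporary tetrahydrofuran again → hydrogenolysis.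
3. Enabling feature: C1 is benzylic to both arenes. The oxygen at C4' (para to C1') makes the C1–O bond ionisable, and arene carbon C8a (para to the C6 methoxy group, the only free position ortho to C4 because C5 bears OMe) closes the six-membered ring with a single regiochemical outcome.
4. Stereochemistry: C3 from the Rh/DuPhos hydrogenation; C2 from alkylation trans to the C3 benzyl group on the lactone; C1 in the ring closure (all-equatorial chair, 1,2-trans). No centre is touched afterwards.

Key step: step 9

Remark: tetralin numbering is used throughout (C1 = CH–aryl, C2 and C3 = CH–CH2OH, C4 = CH2, C5/C6 = OMe, C7 = OH, primed atoms = pendant ring). The target is (1R,2S,3S), with the aryl group and the C2 and C3 substituents mutually trans.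

**Route**

Step 1
Reactants: 1 2,3,4-trihydroxybenzaldehyde
Product: 2 4-(benzyloxy)-2,3-dihydroxybenzaldehyde
Conditions: BnBr (1.0 equiv), NaHCO3 (1.2 equiv), KI (cat.), MeCN, 60 °C
Reagents that add atoms: benzyl bromide, BrCc1ccccc1
Why: Williamson etherification under a weak base should be selective for the 4-OH, the most acidic phenol (para to the formyl group), because the 2-OH is held in a hydrogen bond to the carbonyl and the 3-OH is the least acidic.

Step 2
Reactants: 2 4-(benzyloxy)-2,3-dihydroxybenzaldehyde
Product: 3 4-(benzyloxy)-2,3-dimethoxybenzaldehyde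
Conditions: MeI (3 equiv), K2CO3 (3 equiv), DMF, 40 °C
Reagents that add atoms: iodomethane, CI
Why: Exhaustive Williamson O-methylation of the two remaining phenols, to which the aldehyde and the benzyl ether are inert.

Step 3
Reactants: 3 4-(benzyloxy)-2,3-dimethoxybenzaldehyde; 4 dimethyl succinate
Product: 5 (E)-4-[4-(benzyloxy)-2,3-dimethoxyphenyl]-3-(methoxycarbonyl)but-3-enoic acid
Conditions: NaOMe (1.5 equiv), MeOH, reflux; then 1 M HCl
Reagents that add atoms: none
Why: Stobbe condensation, in which the succinate enolate adds to the aldehyde, the aldolate lactonises to a paraconate and E1cB ring opening gives the half-ester with the free acid on the CH2 arm, mainly as the E alkene; no stereocentre is formed.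

Step 4
Reactants: 5 (E)-4-[4-(benzyloxy)-2,3-dimethoxyphenyl]-3-(methoxycarbonyl)but-3-enoic acid
Product: 6 (3S)-4-[4-(benzyloxy)-2,3-dimethoxyphenyl]-3-(methoxycarbonyl)butanoic acid
Conditions: [Rh(cod)((R,R)-Et-DuPhos)]OTf (1 mol %), H2 (6 bar), MeOH, rt
Reagents that add atoms: none
Why: Rh–bisphospholane asymmetric hydrogenation of a β-aryl itaconate half-ester, a standard substrate class in which carboxyl/ester chelation fixes the alkene face, so the ligand sets the new centre (later C3); the R,R ligand is expected to give the 3S acid (the S,S ligand is used if the first run shows the opposite sense), and the cationic Rh catalyst should leave the benzyl ether alone.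

Step 5
Reactants: 6 (3S)-4-[4-(benzyloxy)-2,3-dimethoxyphenyl]-3-(methoxycarbonyl)butanoic acid
Product: 8 (4S)-4-[4-(benzyloxy)-2,3-dimethoxybenzyl]dihydrofuran-2(3H)-one, via hydroxy acid 7 (not isolated)
Conditions: LiOH·H2O (1.0 equiv), MeOH, evaporate; LiBH4 (2 equiv), THF, 0 °C to rt; then 2 M HCl, rt
Reagents that add atoms: none
Why: Chemoselective ester reduction followed by lactonisation: LiBH4 reduces the methyl ester but not the lithium carboxylate, and the γ-hydroxy acid closes to the γ-lactone on acidification without touching the stereocentre.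

Step 6
Reactants: 8 (4S)-4-[4-(benzyloxy)-2,3-dimethoxybenzyl]dihydrofuran-2(3H)-one
Product: 10 (3R,4S)-4-[4-(benzyloxy)-2,3-dimethoxybenzyl]-3-(dimethoxymethyl)dihydrofuran-2(3H)-one, via ketene silyl acetal 9 (not isolated)
Conditions: LDA, THF, −78 °C; TMSCl; solvent change to CH2Cl2; HC(OMe)3, TMSOTf (10 mol %), −78 °C
Reagents that add atoms: trimethyl orthoformate, COC(OC)OC
Why: Mukaiyama-type alkylation of the lactone ketene silyl acetal by the dimethoxycarbenium ion (from the orthoformate and catalytic TMSOTf) puts C1 on at the aldehyde oxidation level without a free 1,3-dicarbonyl, and the electrophile approaches anti to the C4 benzyl group, which sets the 3,4-trans relation (C2 of the tetralin).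

Step 7
Reactants: 10 (3R,4S)-4-[4-(benzyloxy)-2,3-dimethoxybenzyl]-3-(dimethoxymethyl)dihydrofuran-2(3H)-one
Product: 12 (3S,4S)-4-[4-(benzyloxy)-2,3-dimethoxybenzyl]-3-(hydroxymethyl)tetrahydrofuran-2-ol, via diol acetal 11 (not isolated)
Conditions: LiAlH4, THF, 0 °C; aqueous NaOH work-up; then THF/1 M HCl (4:1), rt, short contact
Reagents that add atoms: water, O
Why: Hydride reduction of the lactone leaves the acetal intact, and acetal hydrolysis then gives an aldehyde that only the hydroxyl of the C3 arm can capture as a five-membered lactol (the C2 arm would give a four-membered ring), so the temporary ring moves from the C2 carboxyl carbon to C1; no stereocentre is touched, and the trans lactone becomes the cis-3,4-disubstituted lactol that the tetralin needs.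

Step 8
Reactants: 13 4-bromo-2-methoxyphenol
Product: 14 1-(benzyloxy)-4-bromo-2-methoxybenzene
Conditions: BnBr, K2CO3, acetone, reflux
Reagents that add atoms: benzyl bromide, BrCc1ccccc1
Why: Williamson etherification masks the phenol so that the aryl bromide can be turned into a Grignard reagent.

Step 9
Reactants: 12 (3S,4S)-4-[4-(benzyloxy)-2,3-dimethoxybenzyl]-3-(hydroxymethyl)tetrahydrofuran-2-ol; 14 1-(benzyloxy)-4-bromo-2-methoxybenzene
Product: 17 [(1R,2S,3S)-7-(benzyloxy)-1-[4-(benzyloxy)-3-methoxyphenyl]-5,6-dimethoxy-1,2,3,4-tetrahydronaphthalene-2,3-diyl]dimethanol, via aryl Grignard reagent 15 (not isolated), via seco triol 16 (not isolated)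
Conditions: 14 (3.5 equiv), Mg, THF, 50 °C; add 12, 0 °C to rt; aq. NH4Cl; crude 16, TFA (10 equiv), CH2Cl2 (0.02 M), 0 °C to rt; K2CO3, MeOH work-up
Reagents that add atoms: none
Why: Grignard reagent 15 deprotonates the two hydroxyls of 12 and then adds to the C1 aldehyde carbon of the ring-opened lactol (1,2-addition, the usual arylation of lactols), which forms the bond between the pendant-ring ipso carbon and C1 and gives triol 16 as a C1 epimer mixture that is not separated because both epimers ionise to the same cation. In TFA the benzylic C1–OH leaves to give a 4-alkoxybenzyl cation stabilised through the pendant ring by the para benzyloxy oxygen, and arene carbon C8a attacks it in an intramolecular Friedel–Crafts alkylation, the closest known reaction type being the acid-mediated conversion of 7-hydroxy-dibenzylbutanediols and 2-aryltetrahydrofuran lignans into aryltetralins. The carbocycle C1–C2–C3–C4–C4a–C8a closes in the six-membered Ar2-6 mode (ortho attack, 6-endo with respect to the C4a=C8a arene bond), while capture of the cation by the C3 hydroxymethyl oxygen (5-exo, 2-aryltetrahydrofuran) is reversible under acid and drains into the irreversible C–C closure. C1 is the only new stereocentre and is set by the existing C2 and C3 centres, because in the chair-like transition state the pendant aryl, C2–CH2OH and C3–CH2OH are all equatorial, which gives the 1,2-trans-2,3-trans (1R,2S,3S) arrangement. Regiochemistry on the pendant ring is fixed by the position of magnesium (para to OBn), and on the other ring by the substitution pattern, C8a being the only free carbon ortho to C4 and para to the C6 methoxy group. C- over O-alkylation and the integrity of C2 rely on low temperature, high dilution and short acid contact, so that the cation closes faster than it loses the C2 proton.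

Step 10
Reactants: 17 [(1R,2S,3S)-7-(benzyloxy)-1-[4-(benzyloxy)-3-methoxyphenyl]-5,6-dimethoxy-1,2,3,4-tetrahydronaphthalene-2,3-diyl]dimethanol
Product: 18 [(1R,2S,3S)-7-hydroxy-1-(4-hydroxy-3-methoxyphenyl)-5,6-dimethoxy-1,2,3,4-tetrahydronaphthalene-2,3-diyl]dimethanol
Conditions: H2 (1 atm), 10% Pd/C, EtOAc/MeOH, rt
Reagents that add atoms: none
Why: Hydrogenolysis of both aryl benzyl ethers over Pd/C should leave the diarylmethine centre, the methyl ethers and the primary alcohols untouched, so no stereocentre is affected.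

**Compound list**

1 | 2,3,4-trihydroxybenzaldehyde | O=Cc1ccc(O)c(O)c1O | starting material
2 | 4-(benzyloxy)-2,3-dihydroxybenzaldehyde | O=Cc1ccc(OCc2ccccc2)c(O)c1O | intermediate
3 | 4-(benzyloxy)-2,3-dimethoxybenzaldehyde | O=Cc1ccc(OCc2ccccc2)c(OC)c1OC | intermediate
4 | dimethyl succinate | COC(=O)CCC(=O)OC | starting material
5 | (E)-4-[4-(benzyloxy)-2,3-dimethoxyphenyl]-3-(methoxycarbonyl)but-3-enoic acid | OC(=O)C/C(=C\c1ccc(OCc2ccccc2)c(OC)c1OC)C(=O)OC | intermediate
6 | (3S)-4-[4-(benzyloxy)-2,3-dimethoxyphenyl]-3-(methoxycarbonyl)butanoic acid | COc1c(OC)c(OCc2ccccc2)ccc1C[C@H](C(=O)OC)CC(=O)O | intermediate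
7 | (3S)-4-[4-(benzyloxy)-2,3-dimethoxyphenyl]-3-(hydroxymethyl)butanoic acid | COc1c(OC)c(OCc2ccccc2)ccc1C[C@H](CO)CC(=O)O | intermediate (not isolated)
8 | (4S)-4-[4-(benzyloxy)-2,3-dimethoxybenzyl]dihydrofuran-2(3H)-one | COc1c(OC)c(OCc2ccccc2)ccc1C[C@@H]1COC(=O)C1 | intermediate
9 | {[(4S)-4-[4-(benzyloxy)-2,3-dimethoxybenzyl]-4,5-dihydrofuran-2-yl]oxy}trimethylsilane | COc1c(OC)c(OCc2ccccc2)ccc1C[C@@H]1COC(O[Si](C)(C)C)=C1 | intermediate (not isolated)
10 | (3R,4S)-4-[4-(benzyloxy)-2,3-dimethoxybenzyl]-3-(dimethoxymethyl)dihydrofuran-2(3H)-one | COc1c(OC)c(OCc2ccccc2)ccc1C[C@@H]1COC(=O)[C@H]1C(OC)OC | intermediate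
11 | (2S,3S)-2-[4-(benzyloxy)-2,3-dimethoxybenzyl]-3-(dimethoxymethyl)butane-1,4-diol | COc1c(OC)c(OCc2ccccc2)ccc1C[C@H](CO)[C@@H](CO)C(OC)OC | intermediate (not isolated)
12 | (3S,4S)-4-[4-(benzyloxy)-2,3-dimethoxybenzyl]-3-(hydroxymethyl)tetrahydrofuran-2-ol (anomer mixture) | COc1c(OC)c(OCc2ccccc2)ccc1C[C@@H]1COC(O)[C@@H]1CO | intermediate
13 | 4-bromo-2-methoxyphenol | COc1cc(Br)ccc1O | starting material
14 | 1-(benzyloxy)-4-bromo-2-methoxybenzene | COc1cc(Br)ccc1OCc1ccccc1 | intermediate
15 | [4-(benzyloxy)-3-methoxyphenyl]magnesium bromide | COc1cc([Mg]Br)ccc1OCc1ccccc1 | intermediate (not isolated)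
16 | (2S,3S)-2-{[4-(benzyloxy)-3-methoxyphenyl](hydroxy)methyl}-3-[4-(benzyloxy)-2,3-dimethoxybenzyl]butane-1,4-diol (C1 epimer mixture) | COc1c(OC)c(OCc2ccccc2)ccc1C[C@H](CO)[C@@H](CO)C(O)c1ccc(OCc2ccccc2)c(OC)c1 | intermediate (not isolated)
17 | [(1R,2S,3S)-7-(benzyloxy)-1-[4-(benzyloxy)-3-methoxyphenyl]-5,6-dimethoxy-1,2,3,4-tetrahydronaphthalene-2,3-diyl]dimethanol | COc1cc([C@@H]2c3cc(OCc4ccccc4)c(OC)c(OC)c3C[C@H](CO)[C@H]2CO)ccc1OCc1ccccc1 | intermediate
18 | [(1R,2S,3S)-7-hydroxy-1-(4-hydroxy-3-methoxyphenyl)-5,6-dimethoxy-1,2,3,4-tetrahydronaphthalene-2,3-diyl]dimethanol | COc1cc([C@@H]2c3cc(O)c(OC)c(OC)c3C[C@H](CO)[C@H]2CO)ccc1O | target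

**Step count and risks**

Total step count: 10. Longest linear sequence: 9 steps (steps 1–7, 9, 10); step 8 is a one-step side branch.

Risk 1 (step 9). In the acid stage the C1 cation may be held as the 2-aryltetrahydrofuran (capture by the C3 hydroxymethyl oxygen), or may lose the C2 proton to a styrene. Either could win over attack by C8a, which is only moderately nucleophilic because its para methoxy group is twisted by two ortho substituents. The outcome would be incomplete ring closure and erosion of configuration at C2. The fallback sets out from lactone 8 and comes back at 17. The lithium enolate of 8 (LDA, THF, −78 °C) is added to commercial 4-(benzyloxy)-3-methoxybenzaldehyde, which gives the trans aldol adduct, (3R,4S)-3-{[4-(benzyloxy)-3-methoxyphenyl](hydroxy)methyl}-4-[4-(benzyloxy)-2,3-dimethoxybenzyl]dihydrofuran-2(3H)-one F1. TFA in CH2Cl2 then closes the carbocycle while the lactone still ties up both oxygenated arms, so no hydroxyl can trap the cation; this should give the trans-fused lactone (3aS,9R,9aS)-7-(benzyloxy)-9-[4-(benzyloxy)-3-methoxyphenyl]-5,6-dimethoxy-3a,4,9,9a-tetrahydronaphtho[2,3-c]furan-1(3H)-one F2. LiAlH4 in THF reduces F2 to 17.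

Risk 2 (step 6). C-alkylation of the ketene silyl acetal by the dimethoxycarbenium ion may be slower than desilylation, the product may lose methanol to the α-methoxymethylene lactone, and the facial selectivity may be incomplete. The fallback sets out from lactone 8 and comes back at 16. A crossed Claisen condensation of the enolate of 8 (LiHMDS, 2.2 equiv, THF, −78 °C to 0 °C) with commercial methyl 4-(benzyloxy)-3-methoxybenzoate should give the keto lactone (3R,4S)-3-[4-(benzyloxy)-3-methoxybenzoyl]-4-[4-(benzyloxy)-2,3-dimethoxybenzyl]dihydrofuran-2(3H)-one F3, the trans isomer being the stable epimer of this enolisable 1,3-dicarbonyl compound. LiAlH4 (excess, THF, 0 °C to reflux) reduces ketone and lactone to triol 16, which enters the acid stage of step 9.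

Risk 3 (step 7). During acetal hydrolysis the ring-opened hydroxy aldehyde can enolise. This would epimerise C2 toward the more stable trans-disubstituted lactol and end as the 2,3-cis tetralin. The fallback sets out from diol acetal 11 (isolated after the LiAlH4 reduction) and comes back at 17; it never passes through a free aldehyde.
- Camphorsulfonic acid (cat.) with 4 Å sieves in CH2Cl2 closes 11 to the cyclic acetal [(3S,4S)-4-[4-(benzyloxy)-2,3-dimethoxybenzyl]-2-methoxytetrahydrofuran-3-yl]methanol F4.
- Benzenesulfinic acid and CaCl2 in CH2Cl2 exchange the methoxy group for the sulfone, giving [(3S,4S)-4-[4-(benzyloxy)-2,3-dimethoxybenzyl]-2-(phenylsulfonyl)tetrahydrofuran-3-yl]methanol F5.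
- Grignard reagent 15 with ZnBr2 in THF displaces the sulfinate through the cyclic oxocarbenium ion and forms the aryl–C1 bond, giving [(3S,4S)-2-[4-(benzyloxy)-3-methoxyphenyl]-4-[4-(benzyloxy)-2,3-dimethoxybenzyl]tetrahydrofuran-3-yl]methanol F6.
- TFA in CH2Cl2 opens the benzylic ether of F6 and closes the carbocycle to 17.

Further compounds
F1 | step 9 | (3R,4S)-3-{[4-(benzyloxy)-3-methoxyphenyl](hydroxy)methyl}-4-[4-(benzyloxy)-2,3-dimethoxybenzyl]dihydrofuran-2(3H)-one | COc1c(OC)c(OCc2ccccc2)ccc1C[C@@H]1COC(=O)[C@H]1C(O)c1ccc(OCc2ccccc2)c(OC)c1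
F2 | step 9 | (3aS,9R,9aS)-7-(benzyloxy)-9-[4-(benzyloxy)-3-methoxyphenyl]-5,6-dimethoxy-3a,4,9,9a-tetrahydronaphtho[2,3-c]furan-1(3H)-one | COc1cc([C@@H]2c3cc(OCc4ccccc4)c(OC)c(OC)c3C[C@@H]3COC(=O)[C@@H]23)ccc1OCc1ccccc1
F3 | step 6 | (3R,4S)-3-[4-(benzyloxy)-3-methoxybenzoyl]-4-[4-(benzyloxy)-2,3-dimethoxybenzyl]dihydrofuran-2(3H)-one | COc1c(OC)c(OCc2ccccc2)ccc1C[C@@H]1COC(=O)[C@H]1C(=O)c1ccc(OCc2ccccc2)c(OC)c1
F4 | step 7 | [(3S,4S)-4-[4-(benzyloxy)-2,3-dimethoxybenzyl]-2-methoxytetrahydrofuran-3-yl]methanol | COc1c(OC)c(OCc2ccccc2)ccc1C[C@@H]1COC(OC)[C@@H]1CO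
F5 | step 7 | [(3S,4S)-4-[4-(benzyloxy)-2,3-dimethoxybenzyl]-2-(phenylsulfonyl)tetrahydrofuran-3-yl]methanol | COc1c(OC)c(OCc2ccccc2)ccc1C[C@@H]1COC([C@@H]1CO)S(=O)(=O)c1ccccc1
F6 | step 7 | [(3S,4S)-2-[4-(benzyloxy)-3-methoxyphenyl]-4-[4-(benzyloxy)-2,3-dimethoxybenzyl]tetrahydrofuran-3-yl]methanol | COc1c(OC)c(OCc2ccccc2)ccc1C[C@@H]1COC([C@@H]1CO)c1ccc(OCc2ccccc2)c(OC)c1
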